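Retrosynthesis: the C6 ester C–O bond and the two acid protecting groups are cut first, then 6β-OH goes back to a C6 ketone. The C5–C10 and C8–C9 bonds are then cut together, which opens both rings to an acyclic triene. That chain is cut at C7=C8 (aldol), C1–C10 (sp3–sp2 coupling) and C3–C4 (conjugate allylation).
Enabling feature: ring B (C5–C10) carries O on C6 and carbonyl groups on C8 and C9. C9–C10 (acyl on C9) is therefore an acrylate-type 2π unit and C5–C6–C7–C8 (O on C6, acyl on C8) a 2-oxy-diene. The two are already joined by the C1–C4 chain of ring A, so the molecule holds an intramolecular Diels–Alder retron.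
Forward: the chain is built by a Hosomi–Sakurai reaction, a B-alkyl Suzuki–Miyaura coupling and an aldol condensation. One intramolecular Diels–Alder reaction then closes rings A and B together. The C6 ketone is reduced, the alcohol esterified, and the tert-butyl esters removed.
Stereochemistry: the absolute sense comes from a (4S)-4-benzyloxazolidinone on the C9 carbonyl. C5, C8, C9 and C10 follow from the three alkene geometries and the endo transition state. C6 follows from hydride attack on the open α face of the trans-decalone.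

Key step: step 10

Remark: drimane numbering is used throughout (ring carbons C1–C10, C11 on C9, C12 on C8, β = face of the C10 methyl). tert-Butyl glyoxylate (13) is taken as a purchasable reagent, distilled before use.

Step 1
Reactants: 1 mesityl oxide; 2 allyltrimethylsilane
Product: 3 4,4-dimethylhept-6-en-2-one
Conditions: TiCl4, CH2Cl2, −78 °C; H2O
Reagents that add atoms: none
Why: Hosomi–Sakurai conjugate allylation of the TiCl4-activated enone at its β,β-disubstituted carbon should create the quaternary C4 with the C1–C3 arm and the C5–C6–C7 ketone arm in place (no stereocenter).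

Step 2
Reactants: 3 4,4-dimethylhept-6-en-2-one
Product: 4 2-(2,2-dimethylpent-4-en-1-yl)-2-methyl-1,3-dioxolane
Conditions: HOCH2CH2OH, TsOH (cat.), toluene, reflux, Dean–Stark
Reagents that add atoms: ethylene glycol OCCO
Why: Acid-catalysed ketalisation masks the ketone, which 9-BBN would otherwise reduce in step 4.

Step 3
Reactants: 5 tert-butyl acetoacetate
Product: 6 tert-butyl (2E)-3-{[(trifluoromethyl)sulfonyl]oxy}but-2-enoate
Conditions: Tf2O, aq Me4NOH, toluene, 5 °C → rt
Reagents that add atoms: trifluoromethanesulfonic anhydride FC(F)(F)S(=O)(=O)OS(=O)(=O)C(F)(F)F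
Why: Enol triflation of a β-keto ester with a non-chelating counter-ion should give the (E)-enol triflate (triflate trans to the ester), which fixes the later C9=C10 geometry.

Step 4
Reactants: 4 2-(2,2-dimethylpent-4-en-1-yl)-2-methyl-1,3-dioxolane; 6 tert-butyl (2E)-3-{[(trifluoromethyl)sulfonyl]oxy}but-2-enoate
Product: 8 tert-butyl (2E)-3,7,7-trimethyl-8-(2-methyl-1,3-dioxolan-2-yl)oct-2-enoate, via alkyl-9-BBN borane 7 (not isolated)
Conditions: 9-BBN, THF, 0 °C → rt; then 6, PdCl2(dppf) (5 mol %), aq K3PO4, DMF, rt → 50 °C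
Reagents that add atoms: none
Why: Anti-Markovnikov hydroboration followed by B-alkyl Suzuki–Miyaura coupling forms C1–C10 with retention of the triflate geometry, so the (E)-β-methyl enoate should result.

Step 5
Reactants: 8 tert-butyl (2E)-3,7,7-trimethyl-8-(2-methyl-1,3-dioxolan-2-yl)oct-2-enoate
Product: 9 (2E)-3,7,7-trimethyl-9-oxodec-2-enoic acid
Conditions: TFA/CH2Cl2 (1:3), rt; then H2O/THF, rt
Reagents that add atoms: water O
Why: Acidolysis of the tert-butyl ester and aqueous-acid hydrolysis of the dioxolane occur in one operation, and the conjugated trisubstituted alkene should not isomerise under these conditions.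

Step 6
Reactants: 9 (2E)-3,7,7-trimethyl-9-oxodec-2-enoic acid; 10 (4S)-4-benzyl-1,3-oxazolidin-2-one
Product: 12 (4S)-4-benzyl-3-[(2E)-3,7,7-trimethyl-9-oxodec-2-enoyl]-1,3-oxazolidin-2-one, via mixed pivalic anhydride 11 (not isolated)
Conditions: PivCl, Et3N, THF, −20 °C; then LiCl, 10, −20 °C → rt
Reagents that add atoms: none
Why: N-Acylation of the oxazolidinone through the mixed pivalic anhydride takes place at the less hindered enoyl carbonyl and leaves the auxiliary stereocenter untouched.

Step 7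
Reactants: 12 (4S)-4-benzyl-3-[(2E)-3,7,7-trimethyl-9-oxodec-2-enoyl]-1,3-oxazolidin-2-one; 13 tert-butyl glyoxylate
Product: 15 tert-butyl (10E)-12-[(4S)-4-benzyl-2-oxo-1,3-oxazolidin-3-yl]-2-hydroxy-6,6,10-trimethyl-4,12-dioxododec-10-enoate (both C2 epimers), via dicyclohexylboron enolate 14 (not isolated)
Conditions: Cy2BCl, Et3N, Et2O, −78 → 0 °C; 13, −78 °C; MeOH, pH 7 buffer, H2O2, 0 °C
Reagents that add atoms: none
Why: In this boron aldol reaction Cy2BCl/Et3N should enolise the methyl ketone on the methyl side (C7; the C5 methylene is neopentyl) and not the enoyl imide; the uncontrolled carbinol center is removed in step 8.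

Step 8
Reactants: 15 tert-butyl (10E)-12-[(4S)-4-benzyl-2-oxo-1,3-oxazolidin-3-yl]-2-hydroxy-6,6,10-trimethyl-4,12-dioxododec-10-enoate
Product: 17 tert-butyl (2E,10E)-12-[(4S)-4-benzyl-2-oxo-1,3-oxazolidin-3-yl]-6,6,10-trimethyl-4,12-dioxododeca-2,10-dienoate, via mesylate 16 (not isolated)
Conditions: MsCl, Et3N, CH2Cl2, 0 °C → rt
Reagents that add atoms: none
Why: Mesylation and E1cB elimination should give the thermodynamically favoured (E)-4-oxo-2-enoate (C7=C8).

Step 9
Reactants: 17 tert-butyl (2E,10E)-12-[(4S)-4-benzyl-2-oxo-1,3-oxazolidin-3-yl]-6,6,10-trimethyl-4,12-dioxododeca-2,10-dienoate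
Product: 18 tert-butyl (2E,4Z,10E)-12-[(4S)-4-benzyl-2-oxo-1,3-oxazolidin-3-yl]-4-[(tert-butyldimethylsilyl)oxy]-6,6,10-trimethyl-12-oxododeca-2,4,10-trienoate
Conditions: TBSOTf, Et3N, CH2Cl2, −78 → 0 °C; filtration through Et3N-deactivated silica
Reagents that add atoms: tert-butyldimethylsilyl triflate CC(C)(C)[Si](C)(C)OS(=O)(=O)C(F)(F)F
Why: Soft enolisation toward C5, the only enolisable position of the ketone, should give the (Z)-silyl dienol ether (C4 trans to C7, avoiding A1,3 strain), which is the diene with the tether on the outside.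

Step 10
Reactants: 18 tert-butyl (2E,4Z,10E)-12-[(4S)-4-benzyl-2-oxo-1,3-oxazolidin-3-yl]-4-[(tert-butyldimethylsilyl)oxy]-6,6,10-trimethyl-12-oxododeca-2,4,10-trienoate
Product: 20 tert-butyl (1S,2S,4aS,8aS)-1-{[(4S)-4-benzyl-2-oxo-1,3-oxazolidin-3-yl]carbonyl}-5,5,8a-trimethyl-4-oxodecahydronaphthalene-2-carboxylate, via silyl enol ether cycloadduct 19 (not isolated)
Conditions: Me2AlCl (2.0 equiv), CH2Cl2, −78 → −20 °C; then 1 M HCl/THF, 0 °C → rt
Reagents that add atoms: none
Why: Two equivalents of Me2AlCl convert the imide into the cationic bidentate aluminium chelate (syn carbonyls, s-cis enoyl), whose C9=C10 bond adds across C5 and C8 of the 2-silyloxy diene in an asynchronous intramolecular [4+2] cycloaddition in which C5–C10 formation runs ahead of C8–C9 closure. The closest known reaction type is the oxazolidinone-controlled, dialkylaluminium chloride-promoted intramolecular Diels–Alder reaction of trienimides, together with Lewis-acid Diels–Alder reactions of 2-silyloxy dienes (stepwise limit: Mukaiyama–Michael addition then Michael ring closure). Ring A (C1–C5, C10) closes through the four-carbon tether by the C5–C10 bond (6-exo in the stepwise picture), and ring B (C5–C10) is the new cyclohexene of this type-1 cycloaddition, closed by C8–C9 (6-endo in the stepwise picture). C9 and C10 follow from suprafacial addition to the (E)-enoyl unit (methyl and acyl cis) on its Cα-si face, the face opposite the benzyl group of the (4S)-auxiliary; C5 and C8 follow from the (4Z)-enol ether and (2E)-enoate geometries (C4 and CO2tBu both outside) and from the endo position of the chelated acyl group, which gives the trans ring fusion (H-5 α, CH3-10 β) and the cis 8β,9β-dicarbonyl pattern. The step needs endo over exo and one π face: the cationic chelate favours endo, the benzyl group screens the other face, and the tether fixes the regiochemistry. Acidic work-up hydrolyses the C6=C7 silyl enol ether to the C6 ketone without touching a stereocenter (C7 is CH2).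

Step 11
Reactants: 20 tert-butyl (1S,2S,4aS,8aS)-1-{[(4S)-4-benzyl-2-oxo-1,3-oxazolidin-3-yl]carbonyl}-5,5,8a-trimethyl-4-oxodecahydronaphthalene-2-carboxylate
Product: 22 (1S,2S,4aS,8aS)-2-(tert-butoxycarbonyl)-5,5,8a-trimethyl-4-oxodecahydronaphthalene-1-carboxylic acid, via peroxy acid 21 (not isolated)
Conditions: LiOH, 30% H2O2, THF/H2O (3:1), 0 °C; aq Na2SO3; 1 M HCl to pH 3
Reagents that add atoms: hydrogen peroxide OO
Why: Lithium hydroperoxide should attack the exocyclic imide carbonyl selectively even when it is hindered, and 0 °C with a short reaction time should avoid epimerisation at C8 or C9.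

Step 12
Reactants: 22 (1S,2S,4aS,8aS)-2-(tert-butoxycarbonyl)-5,5,8a-trimethyl-4-oxodecahydronaphthalene-1-carboxylic acid
Product: 23 di-tert-butyl (1S,2S,4aS,8aS)-5,5,8a-trimethyl-4-oxodecahydronaphthalene-1,2-dicarboxylate
Conditions: Cl3CC(=NH)OtBu, BF3·OEt2 (cat.), cyclohexane/CH2Cl2, rt
Reagents that add atoms: tert-butyl 2,2,2-trichloroacetimidate CC(C)(C)OC(=N)C(Cl)(Cl)Cl
Why: Acid-catalysed O-tert-butylation with the trichloroacetimidate transfers a tert-butyl cation to the carboxyl oxygen and so is insensitive to the hindrance at C11; it makes both carboxyls cleavable in one final step.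

Step 13
Reactants: 23 di-tert-butyl (1S,2S,4aS,8aS)-5,5,8a-trimethyl-4-oxodecahydronaphthalene-1,2-dicarboxylate
Product: 24 di-tert-butyl (1S,2S,4R,4aS,8aS)-4-hydroxy-5,5,8a-trimethyldecahydronaphthalene-1,2-dicarboxylate
Conditions: NaBH4, MeOH/THF, −20 → 0 °C
Reagents that add atoms: none
Why: Hydride should attack C6 from the α face because the β face is blocked by the axial methyls on C4 and C10 and the axial C8 ester, giving the axial 6β-alcohol (6R); the tert-butyl ester at C12 is chosen to resist lactonisation by the syn-axial 6β-oxygen.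

Step 14
Reactants: 25 (2E,4E)-hexa-2,4-dienal; 26 malonic acid
Product: 28 (2E,4E,6E)-octa-2,4,6-trienoic acid, via dienylidenemalonic acid 27 (not isolated)
Conditions: pyridine, piperidine (cat.), 90 °C
Reagents that add atoms: none
Why: Knoevenagel–Doebner condensation with decarboxylation should give the (2E) acid while the existing E,E-diene is retained.

Step 15
Reactants: 24 di-tert-butyl (1S,2S,4R,4aS,8aS)-4-hydroxy-5,5,8a-trimethyldecahydronaphthalene-1,2-dicarboxylate; 28 (2E,4E,6E)-octa-2,4,6-trienoic acid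
Product: 30 di-tert-butyl (1S,2S,4R,4aS,8aS)-5,5,8a-trimethyl-4-{[(2E,4E,6E)-octa-2,4,6-trienoyl]oxy}decahydronaphthalene-1,2-dicarboxylate, via Yamaguchi mixed anhydride 29 (not isolated)
Conditions: 2,4,6-Cl3C6H2COCl, Et3N, toluene, rt; then 24, DMAP, toluene, rt → 70 °C
Reagents that add atoms: none
Why: Yamaguchi esterification transfers the trienoyl group through the acyl-DMAP species to the hindered axial alcohol, and the C6 configuration is retained because the C–O bond is not broken.

Step 16
Reactants: 30 di-tert-butyl (1S,2S,4R,4aS,8aS)-5,5,8a-trimethyl-4-{[(2E,4E,6E)-octa-2,4,6-trienoyl]oxy}decahydronaphthalene-1,2-dicarboxylate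
Product: 31 (1S,2S,4R,4aS,8aS)-5,5,8a-trimethyl-4-{[(2E,4E,6E)-octa-2,4,6-trienoyl]oxy}decahydronaphthalene-1,2-dicarboxylic acid (CNP0462207.1)
Conditions: TFA/CH2Cl2 (1:2), 0 °C → rt
Reagents that add atoms: none
Why: Acidolysis of both tert-butyl esters with loss of isobutene should leave the conjugated trienoate ester and all five stereocenters untouched.

Compound list
1 | mesityl oxide (4-methylpent-3-en-2-one) | CC(=O)C=C(C)C | starting material
2 | allyltrimethylsilane | C=CC[Si](C)(C)C | starting material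
3 | 4,4-dimethylhept-6-en-2-one | CC(=O)CC(C)(C)CC=C | intermediate
4 | 2-(2,2-dimethylpent-4-en-1-yl)-2-methyl-1,3-dioxolane | CC1(CC(C)(C)CC=C)OCCO1 | intermediate
5 | tert-butyl acetoacetate | CC(=O)CC(=O)OC(C)(C)C | starting material
6 | tert-butyl (2E)-3-{[(trifluoromethyl)sulfonyl]oxy}but-2-enoate | CC(C)(C)OC(=O)/C=C(/OS(=O)(=O)C(F)(F)F)C | intermediate
7 | 9-[4,4-dimethyl-5-(2-methyl-1,3-dioxolan-2-yl)pentyl]-9-borabicyclo[3.3.1]nonane | CC1(CC(C)(C)CCCB2C3CCCC2CCC3)OCCO1 | intermediate
8 | tert-butyl (2E)-3,7,7-trimethyl-8-(2-methyl-1,3-dioxolan-2-yl)oct-2-enoate | CC1(CC(C)(C)CCC/C(C)=C/C(=O)OC(C)(C)C)OCCO1 | intermediate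
9 | (2E)-3,7,7-trimethyl-9-oxodec-2-enoic acid | CC(=O)CC(C)(C)CCC/C(C)=C/C(=O)O | intermediate
10 | (4S)-4-benzyl-1,3-oxazolidin-2-one | O=C1N[C@@H](Cc2ccccc2)CO1 | starting material
11 | (2E)-3,7,7-trimethyl-9-oxodec-2-enoic pivalic anhydride | CC(=O)CC(C)(C)CCC/C(C)=C/C(=O)OC(=O)C(C)(C)C | intermediate
12 | (4S)-4-benzyl-3-[(2E)-3,7,7-trimethyl-9-oxodec-2-enoyl]-1,3-oxazolidin-2-one | CC(=O)CC(C)(C)CCC/C(C)=C/C(=O)N1[C@@H](Cc2ccccc2)COC1=O | intermediate
13 | tert-butyl glyoxylate | O=CC(=O)OC(C)(C)C | starting material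
14 | dicyclohexylboron enolate of 12 (enolised at the methyl group) | C=C(OB(C1CCCCC1)C1CCCCC1)CC(C)(C)CCC/C(C)=C/C(=O)N1[C@@H](Cc2ccccc2)COC1=O | intermediate
15 | tert-butyl (10E)-12-[(4S)-4-benzyl-2-oxo-1,3-oxazolidin-3-yl]-2-hydroxy-6,6,10-trimethyl-4,12-dioxododec-10-enoate (both C2 epimers) | CC(C)(C)OC(=O)C(O)CC(=O)CC(C)(C)CCC/C(C)=C/C(=O)N1[C@@H](Cc2ccccc2)COC1=O | intermediate
16 | 2-O-methanesulfonate of 15 | CC(C)(C)OC(=O)C(OS(C)(=O)=O)CC(=O)CC(C)(C)CCC/C(C)=C/C(=O)N1[C@@H](Cc2ccccc2)COC1=O | intermediate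
17 | tert-butyl (2E,10E)-12-[(4S)-4-benzyl-2-oxo-1,3-oxazolidin-3-yl]-6,6,10-trimethyl-4,12-dioxododeca-2,10-dienoate | CC(C)(C)OC(=O)/C=C/C(=O)CC(C)(C)CCC/C(C)=C/C(=O)N1[C@@H](Cc2ccccc2)COC1=O | intermediate
18 | tert-butyl (2E,4Z,10E)-12-[(4S)-4-benzyl-2-oxo-1,3-oxazolidin-3-yl]-4-[(tert-butyldimethylsilyl)oxy]-6,6,10-trimethyl-12-oxododeca-2,4,10-trienoate | CC(C)(C)OC(=O)/C=C/C(O[Si](C)(C)C(C)(C)C)=C/C(C)(C)CCC/C(C)=C/C(=O)N1[C@@H](Cc2ccccc2)COC1=O | intermediate
19 | tert-butyl (1S,2S,4aS,8aS)-1-{[(4S)-4-benzyl-2-oxo-1,3-oxazolidin-3-yl]carbonyl}-4-[(tert-butyldimethylsilyl)oxy]-5,5,8a-trimethyl-1,2,4a,5,6,7,8,8a-octahydronaphthalene-2-carboxylate | CC(C)(C)[Si](C)(C)OC1=C[C@H](C(=O)OC(C)(C)C)[C@H](C(=O)N3[C@@H](Cc4ccccc4)COC3=O)[C@@]2(C)CCCC(C)(C)[C@H]12 | intermediate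
20 | tert-butyl (1S,2S,4aS,8aS)-1-{[(4S)-4-benzyl-2-oxo-1,3-oxazolidin-3-yl]carbonyl}-5,5,8a-trimethyl-4-oxodecahydronaphthalene-2-carboxylate (5α-H, 10β-CH3, 8β- and 9β-carbonyl) | O=C1C[C@H](C(=O)OC(C)(C)C)[C@H](C(=O)N3[C@@H](Cc4ccccc4)COC3=O)[C@@]2(C)CCCC(C)(C)[C@H]12 | intermediate
21 | (1S,2S,4aS,8aS)-2-(tert-butoxycarbonyl)-5,5,8a-trimethyl-4-oxodecahydronaphthalene-1-carboperoxoic acid | O=C1C[C@H](C(=O)OC(C)(C)C)[C@H](C(=O)OO)[C@@]2(C)CCCC(C)(C)[C@H]12 | intermediate
22 | (1S,2S,4aS,8aS)-2-(tert-butoxycarbonyl)-5,5,8a-trimethyl-4-oxodecahydronaphthalene-1-carboxylic acid | O=C1C[C@H](C(=O)OC(C)(C)C)[C@H](C(=O)O)[C@@]2(C)CCCC(C)(C)[C@H]12 | intermediate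
23 | di-tert-butyl (1S,2S,4aS,8aS)-5,5,8a-trimethyl-4-oxodecahydronaphthalene-1,2-dicarboxylate | O=C1C[C@H](C(=O)OC(C)(C)C)[C@H](C(=O)OC(C)(C)C)[C@@]2(C)CCCC(C)(C)[C@H]12 | intermediate
24 | di-tert-butyl (1S,2S,4R,4aS,8aS)-4-hydroxy-5,5,8a-trimethyldecahydronaphthalene-1,2-dicarboxylate (6β-OH) | O[C@@H]1C[C@H](C(=O)OC(C)(C)C)[C@H](C(=O)OC(C)(C)C)[C@@]2(C)CCCC(C)(C)[C@H]12 | intermediate
25 | (2E,4E)-hexa-2,4-dienal | C/C=C/C=C/C=O | starting material
26 | malonic acid | OC(=O)CC(=O)O | starting material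
27 | [(2E,4E)-hexa-2,4-dien-1-ylidene]propanedioic acid | C/C=C/C=C/C=C(C(=O)O)C(=O)O | intermediate
28 | (2E,4E,6E)-octa-2,4,6-trienoic acid | C/C=C/C=C/C=C/C(=O)O | intermediate
29 | (2E,4E,6E)-octa-2,4,6-trienoic 2,4,6-trichlorobenzoic anhydride | C/C=C/C=C/C=C/C(=O)OC(=O)c1c(Cl)cc(Cl)cc1Cl | intermediate
30 | di-tert-butyl (1S,2S,4R,4aS,8aS)-5,5,8a-trimethyl-4-{[(2E,4E,6E)-octa-2,4,6-trienoyl]oxy}decahydronaphthalene-1,2-dicarboxylate | C/C=C/C=C/C=C/C(=O)O[C@@H]1C[C@H](C(=O)OC(C)(C)C)[C@H](C(=O)OC(C)(C)C)[C@@]2(C)CCCC(C)(C)[C@H]12 | intermediate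
31 | (1S,2S,4R,4aS,8aS)-5,5,8a-trimethyl-4-{[(2E,4E,6E)-octa-2,4,6-trienoyl]oxy}decahydronaphthalene-1,2-dicarboxylic acid | C/C=C/C=C/C=C/C(=O)O[C@@H]1C[C@H](C(=O)O)[C@H](C(=O)O)[C@@]2(C)CCCC(C)(C)[C@H]12 | target

Total step count: 16. Longest linear sequence: 14 (steps 1, 2, 4–13, 15, 16); steps 3 and 14 are side branches.

Steps most likely to fail

Step 10. The β,β-disubstituted enoyl imide may react too slowly with the ester-deactivated silyloxy diene, so that the Lewis acid protodesilylates the dienol ether first. Endo/exo or π-facial selectivity may also erode, because the trans-fused transition state has to build the 1,3-diaxial methyl/methyl contact between C4 and C10. The fallback replaces the Lewis-acid cycloaddition by an anionic intramolecular double Michael reaction. It sets out from 17: LiHMDS in THF at −78 °C removes a C5 proton to give the cross-conjugated lithium dienolate F1, in which lithium can chelate the imide carbonyls. On warming to 0 °C, C5 should add to C10 and the resulting imide enolate should close onto C8; protonation returns the route at ketone 20.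

Step 15. Acyl transfer to the 6β-hydroxyl, which is syn-axial to two methyl groups and the C8 ester, may be too slow, so that the activated trienoyl donor isomerises or oligomerises through a dienyl ketene before it is captured. The fallback builds the triene on the ester. It sets out from 24, which is acylated with diethylphosphonoacetic acid and DCC (the small phosphonoketene is the acylating species) to give the phosphonoacetate F2, di-tert-butyl (1S,2S,4R,4aS,8aS)-4-{[(diethoxyphosphoryl)acetyl]oxy}-5,5,8a-trimethyldecahydronaphthalene-1,2-dicarboxylate. Horner–Wadsworth–Emmons olefination of F2 with (2E,4E)-hexa-2,4-dienal 25 (LiCl, DBU, MeCN) should form the 2E double bond and return the route at 30.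

Step 13. The 6β-alkoxide that forms during reduction sits syn-axial to the C12 ester and may close the 6,12-lactone with loss of tert-butoxide; the hindered ketone may also be reduced incompletely. The fallback never liberates the alcohol. It sets out from 23 and uses (2E,4E,6E)-octa-2,4,6-trienoyl chloride F3, made from 28 with oxalyl chloride and catalytic DMF. L-Selectride in THF at −78 °C should deliver hydride from the α face to give the lithium 6β-alkoxide F4, which is trapped in the same flask at −78 °C with F3. This returns the route at 30 and bypasses 24 and step 15.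

Further compounds
F1 | step 10 | lithium dienolate of 17 (deprotonated at C5) | [Li+].CC(C)(C)OC(=O)/C=C/C([O-])=C/C(C)(C)CCC/C(C)=C/C(=O)N1[C@@H](Cc2ccccc2)COC1=O
F2 | step 15 | di-tert-butyl (1S,2S,4R,4aS,8aS)-4-{[(diethoxyphosphoryl)acetyl]oxy}-5,5,8a-trimethyldecahydronaphthalene-1,2-dicarboxylate | CCOP(=O)(OCC)CC(=O)O[C@@H]1C[C@H](C(=O)OC(C)(C)C)[C@H](C(=O)OC(C)(C)C)[C@@]2(C)CCCC(C)(C)[C@H]12
F3 | step 13 | (2E,4E,6E)-octa-2,4,6-trienoyl chloride | C/C=C/C=C/C=C/C(=O)Cl
F4 | step 13 | lithium 6β-alkoxide of 24 | [Li+].[O-][C@@H]1C[C@H](C(=O)OC(C)(C)C)[C@H](C(=O)OC(C)(C)C)[C@@]2(C)CCCC(C)(C)[C@H]12
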